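**Retrosynthetic overview**
1. The C2–C1′ bond is made last. A chromon-2-yl carbanion (the C2-zincated 3-prenylchromone, an α-alkoxyvinyl anion and so a masked aroyl anion) adds to C5 of 2-methoxy-1,4-benzoquinone. Two acceptor carbons are joined, and the B ring forms directly as the free 2′,5′-hydroquinone.
2. The 3-prenylchromone comes from an o-hydroxyaryl enaminone and prenyl bromide. The C3–C1″ bond and the pyranone C–O bond form in one cascade.
3. The enaminone comes from 2′,6′-dihydroxy-4′-methoxyacetophenone and DMF dimethyl acetal, which supplies C2.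
4. Ring order: the A ring is bought, the C ring (pyranone) closes in step 2, and the B ring is bought as the quinone and aromatised in step 3. There are no separate protecting-group steps.

Assumption: the target SMILES has no stereocentre and no E/Z-stereogenic double bond (the prenyl terminus carries two methyls), so the compound is achiral and needs no stereocontrol; the acetophenone, DMF-DMA, prenyl bromide, methoxybenzoquinone and TMPZnCl·LiCl solution are taken as catalogue items.

**Step 1**
Reactants: 1 2′,6′-dihydroxy-4′-methoxyacetophenone; 2 N,N-dimethylformamide dimethyl acetal (DMF-DMA)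
Product: 3 (E)-3-(dimethylamino)-1-(2,6-dihydroxy-4-methoxyphenyl)prop-2-en-1-one
Conditions: DMF-DMA (1.5 equiv), toluene, 80 °C, 3 h; cool, filter
Reagents that add atoms: DMF-DMA (2), COC(OC)N(C)C
Why: This is the amide-acetal condensation of a methyl ketone (enaminone formation); the ortho OH groups are hydrogen-bonded to the carbonyl and are poor nucleophiles at 80 °C, and the E geometry is thermodynamic and is lost later.

**Step 2**
Reactants: 3 enaminone; 4 prenyl bromide (1-bromo-3-methylbut-2-ene)
Product: 6 5-hydroxy-7-methoxy-3-(3-methylbut-2-en-1-yl)-4H-chromen-4-one, via aminochromanone hydrobromide 5 (not isolated)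
Conditions: prenyl bromide (1.3 equiv), DMF, 70 °C, 4 h
Reagents that add atoms: prenyl bromide (4), CC(C)=CCBr
Why: This is a domino enaminone C-allylation/chromone annulation, known for allyl and benzyl bromides, in which the soft α-carbon attacks the primary allylic carbon by SN2, either of the two equivalent ortho OH groups closes on the iminium, and loss of Me2NH·HBr aromatises the pyranone (the two transient stereocentres of 5 are destroyed).

**Step 3**
Reactants: 6 5-hydroxy-7-methoxy-3-prenylchromone; 7 2-methoxy-1,4-benzoquinone
Product: 10 artoindonesianin Q [2-(2,5-dihydroxy-4-methoxyphenyl)-5-hydroxy-7-methoxy-3-(3-methylbut-2-en-1-yl)-4H-chromen-4-one], via chromon-2-ylzinc chloride 8 (not isolated), via tris-TMS ether 9 (not isolated)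
Conditions: TMPZnCl·LiCl (2.3 equiv), MgCl2 (1.0 equiv), THF, 0 → 25 °C, 2 h; then [RhCl(cod)]2 (2.5 mol %), TMSCl (4 equiv), 7 (1.2 equiv, slow addition), −20 → 25 °C, 3 h; then 1 M aq HCl, THF, 0 °C, 20 min (Ar)
Reagents that add atoms: 2-methoxy-1,4-benzoquinone (7), COC1=CC(=O)C=CC1=O; transient only (atoms in 8 and 9, absent from 10): TMPZnCl·LiCl, CC1(C)CCCC(C)(C)N1[Zn]Cl.[Li+].[Cl-]; TMSCl, C[Si](C)(C)Cl
Why: Proposed new method: with C3 blocked, C2–H is the most acidic C–H (a vinylogous formate whose carbonyl is activated by the 5-O–Zn chelate and MgCl2), so Knochel-type TMP-zincation (first equivalent on O–H, second on C2–H) turns this normally electrophilic enone β-carbon/masked aroyl carbon into the α-alkoxyvinyl nucleophile 8; Zn→Rh(I) transmetalation and 1,4-carbometalation of the unsubstituted, maleimide-like C5=C6 ene-dione unit of 7 form the bond at C5 (β to the C1 carbonyl, which the methoxy group does not deactivate as a vinylogous ester, and the same site taken in Thiele–Winter acetoxylation and in amine/thiol additions), while TMSCl plus the liberated TMPH trap the enolate and its aromatised tautomer as 9, so that no phenolic proton quenches 8 and no quinone/hydroquinone redox scrambling occurs, and dilute acid then removes the three aryl TMS ethers; the closest known reaction types are the Rh(I)-catalysed, TMSCl-assisted Hayashi–Miyaura-type 1,4-addition of aryl- and 2-heteroarylzinc halides to enones, the Rh-catalysed 1,4-arylation of quinone monoketals and the Pd(II)-catalysed addition of arylboronic acids to benzoquinones; no stereocentre is formed.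

**Compound list**
1 | 2′,6′-dihydroxy-4′-methoxyacetophenone | CC(=O)c1c(O)cc(OC)cc1O | starting material
2 | N,N-dimethylformamide dimethyl acetal | COC(OC)N(C)C | starting material
3 | (E)-3-(dimethylamino)-1-(2,6-dihydroxy-4-methoxyphenyl)prop-2-en-1-one | CN(C)/C=C/C(=O)c1c(O)cc(OC)cc1O | intermediate
4 | prenyl bromide | CC(C)=CCBr | starting material
5 | 2-(dimethylamino)-5-hydroxy-7-methoxy-3-prenylchroman-4-one hydrobromide (racemic diastereomer mixture, transient) | COc1cc(O)c2C(=O)C(CC=C(C)C)C([NH+](C)C)Oc2c1.[Br-] | intermediate
6 | 5-hydroxy-7-methoxy-3-(3-methylbut-2-en-1-yl)-4H-chromen-4-one | COc1cc(O)c2c(=O)c(CC=C(C)C)coc2c1 | intermediate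
7 | 2-methoxy-1,4-benzoquinone | COC1=CC(=O)C=CC1=O | starting material
8 | C2-chlorozincio-3-prenylchromone, 5-O-chlorozinc phenoxide (drawn without LiCl/MgCl2) | COc1cc(O[Zn]Cl)c2c(=O)c(CC=C(C)C)c([Zn]Cl)oc2c1 | intermediate
9 | 5,2′,5′-tris(trimethylsilyl) ether of artoindonesianin Q | COc1cc(O[Si](C)(C)C)c2c(=O)c(CC=C(C)C)c(-c3cc(O[Si](C)(C)C)c(OC)cc3O[Si](C)(C)C)oc2c1 | intermediate
10 | artoindonesianin Q | COc1cc(O)c2c(=O)c(CC=C(C)C)c(-c3cc(O)c(OC)cc3O)oc2c1 | target

**Total step count:** 3. **Longest linear sequence:** 3 (1 → 3 → 6 → 10).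

**Steps most likely to fail**

Step 3 carries the highest risk.
- Failure modes: single-electron reduction of 7 by the organometal with chromone homodimerisation, uncatalysed 1,2-addition at C1=O, some C6 regioisomer, or deactivation of Rh by the quinone.
- Fallback: this sets out from 8 (made from 6 as in step 3) and returns at 10. It fixes the coupling site with a leaving group and replaces conjugate addition with cross-coupling. Commercial 1-bromo-2,4,5-trimethoxybenzene F4 is oxidised with CAN (MeCN–H2O, 0 °C) to 2-bromo-5-methoxy-1,4-benzoquinone F5. Zinc reagent 8 is coupled with it under Pd(0) (Pd(PPh3)4 5 mol %, THF, 25 °C; a Negishi coupling at a vinylogous acyl bromide). This gives 2-(5-hydroxy-7-methoxy-4-oxo-3-prenyl-4H-chromen-2-yl)-5-methoxy-1,4-benzoquinone F6. Shaking with aqueous Na2S2O4 (EtOAc–H2O, rt) reduces it to 10.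

Step 2 is the next most risky.
- Failure modes: O-alkylation of the enaminone carbonyl followed by a [3,3]-shift to the 1,1-dimethylallyl isomer, O- or C-prenylation of the electron-rich A ring, or loss of Me2NH before alkylation.
- Fallback: this sets out from 3 and returns at 6. The pyranone is closed first and the prenyl group is installed by cross-coupling. Iodine (CHCl3, rt; iodocyclisation of the enaminone) gives 5-hydroxy-3-iodo-7-methoxy-4H-chromen-4-one F3. A Stille coupling with tributyl(3-methylbut-2-en-1-yl)stannane (Pd2(dba)3/AsPh3, LiCl, DMF, 60 °C) then gives 6.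

Step 1 is the least risky of the three.
- Failure modes: O-methylation of the second, less firmly chelated phenol by DMF-DMA, or premature cyclisation to the C3-unsubstituted chromone.
- Fallback: this sets out from 1 and returns at 6, bypassing 3 and 5 by inverting the order of bond formation. The lithium trianion of 1 (LiHMDS 3.3 equiv, THF, −78 → 0 °C) is alkylated at the methyl carbon with prenyl bromide 4 to give 1-(2,6-dihydroxy-4-methoxyphenyl)-5-methylhex-4-en-1-one F1. Claisen formylation (ethyl formate, NaH, THF, 0 °C → rt) gives the cyclic hemiacetal 2,5-dihydroxy-7-methoxy-3-prenylchroman-4-one F2 (racemic diastereomer mixture). Warm AcOH dehydrates it to 6.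

**Further compounds**
F1 | step 1 | 1-(2,6-dihydroxy-4-methoxyphenyl)-5-methylhex-4-en-1-one | COc1cc(O)c(C(=O)CCC=C(C)C)c(O)c1
F2 | step 1 | 2,5-dihydroxy-7-methoxy-3-(3-methylbut-2-en-1-yl)chroman-4-one (racemic diastereomer mixture) | COc1cc(O)c2C(=O)C(CC=C(C)C)C(O)Oc2c1
F3 | step 2 | 5-hydroxy-3-iodo-7-methoxy-4H-chromen-4-one | COc1cc(O)c2c(=O)c(I)coc2c1
F4 | step 3 | 1-bromo-2,4,5-trimethoxybenzene (purchased) | COc1cc(OC)c(OC)cc1Br
F5 | step 3 | 2-bromo-5-methoxy-1,4-benzoquinone | COC1=CC(=O)C(Br)=CC1=O
F6 | step 3 | 2-(5-hydroxy-7-methoxy-4-oxo-3-prenyl-4H-chromen-2-yl)-5-methoxy-1,4-benzoquinone | COC1=CC(=O)C(=CC1=O)c1oc2cc(OC)cc(O)c2c(=O)c1CC=C(C)C
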